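**Retrosynthetic overview**

1. Target 10 ⇐ hydroxy-enone 8 by C6-allylation last; the C4 methoxy group and the side chain both steer the allyl group.
2. 8 ⇐ cis-fused bicyclic ketal 5 by C=O reduction, O-methylation and ketal hydrolysis; the temporary tetrahydrofuran ring B masks the C1 ketone and the benzylic OH.
3. 5 ⇐ mixed quinone monoketal 4 by a hydrogen-atom-transfer 5-exo radical cyclisation that differentiates the two enone arms, forms the C6–C2′ bond and turns the vinyl group into the C2′ methyl.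
4. 4 ⇐ oxidative dearomatisation of 4-methoxyphenol 3 captured by (S)-allylic alcohol 2; 2 ⇐ asymmetric vinylation of 3,4,5-trimethoxybenzaldehyde 1.
5. Ring order: aryl ring bought; ring A (cyclohexadienone) from the phenol in step 2; ring B closed in step 3 and opened in step 5.

Assumption: small-group reagents (vinylmagnesium bromide, iodomethane, allyl bromide, water) are given by name and SMILES in the steps and are not numbered.

Numbering: cyclohexenone C1–C6 as in the target, side chain C1′ (carbinol) and C2′ (CH–CH3); bicyclic compounds use 1-benzofuran numbering (C7a = C1, C3a = C6, C5 = C4, C2 = C1′, C3 = C2′).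

**Step 1**
Reactants: 1 3,4,5-trimethoxybenzaldehyde
Product: 2 (1S)-1-(3,4,5-trimethoxyphenyl)prop-2-en-1-ol
Conditions: CH2=CHMgBr (2.4 equiv), ZnCl2 (1.2 equiv), Et2O/THF, 0 °C, then 1,4-dioxane and filtration to give salt-free (CH2=CH)2Zn; (−)-MIB [(2S)-3-exo-morpholinoisoborneol, 10 mol %], toluene, 0 °C; sat. aq. NH4Cl
Reagents that add atoms: vinylmagnesium bromide (C=C[Mg]Br), delivered through divinylzinc made in the flask (C=C[Zn]C=C)
Why: Catalytic enantioselective 1,2-addition of divinylzinc to an aryl aldehyde under amino-alcohol ligand control (Noyori/Oppolzer-type organozinc addition), the (−)-MIB–zinc chelate delivering vinyl to the Si face as it does ethyl from Et2Zn, which sets the carbinol centre (future C1′) as S.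

**Step 2**
Reactants: 2 (1S)-1-(3,4,5-trimethoxyphenyl)prop-2-en-1-ol; 3 4-methoxyphenol
Product: 4 4-methoxy-4-{[(1S)-1-(3,4,5-trimethoxyphenyl)prop-2-en-1-yl]oxy}cyclohexa-2,5-dien-1-one
Conditions: 3 (2.5 equiv) and PhI(OAc)2 (2.5 equiv) added slowly to 2 (1.0 equiv, 0.5 M), MeCN, 4 Å MS, 0 °C
Reagents that add atoms: none
Why: Oxidative dearomatisation of a para-alkoxyphenol with a trivalent-iodine oxidant, the aryloxy-iodane losing PhI to a phenoxenium equivalent that the hydroxyl of 2 captures at the methoxy-bearing para carbon to give the mixed quinone monoketal; no stereocentre is formed (the ketal carbon carries two identical enone arms) and the S centre is untouched because its C–O bond is not broken.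

**Step 3**
Reactants: 4 4-methoxy-4-{[(1S)-1-(3,4,5-trimethoxyphenyl)prop-2-en-1-yl]oxy}cyclohexa-2,5-dien-1-one
Product: 5 (2S,3S,3aR,7aR)-7a-methoxy-3-methyl-2-(3,4,5-trimethoxyphenyl)-2,3,3a,7a-tetrahydro-1-benzofuran-5(4H)-one
Conditions: Fe(acac)3 (0.3 equiv), PhSiH3 (2.0 equiv), Na2HPO4 (1 equiv), EtOH (0.02 M), 60 °C
Reagents that add atoms: none
Why: Iron-hydride hydrogen-atom transfer to the terminal alkene (MHAT, Mukaiyama/Baran-type reductive olefin–enone coupling run intramolecularly) makes the methyl group and a secondary radical at C3 that closes 5-exo-trig onto the β-carbon of one enone arm, after which the α-keto radical is reduced and protonated; the Beckwith–Houk chair transition state with aryl and methyl both pseudo-equatorial picks the diastereotopic arm that leaves the aryl group on the convex face (3aR,7aR, ring fusion necessarily cis) and sets C3 as S with methyl trans to aryl and cis to C4.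

**Step 4**
Reactants: 5 (2S,3S,3aR,7aR)-7a-methoxy-3-methyl-2-(3,4,5-trimethoxyphenyl)-2,3,3a,7a-tetrahydro-1-benzofuran-5(4H)-one
Product: 6 (2S,3S,3aR,5R,7aR)-7a-methoxy-3-methyl-2-(3,4,5-trimethoxyphenyl)-2,3,3a,4,5,7a-hexahydro-1-benzofuran-5-ol
Conditions: NaBH4 (1.2 equiv), CeCl3·7H2O (1.2 equiv), MeOH, −78 °C
Reagents that add atoms: none
Why: Luche 1,2-reduction of the enone, the small hydride attacking from the convex face away from ring B and its inward-pointing C3 methyl (as in carvone to cis-carveol), which gives the 5R alcohol cis to the C3a–C3 bond, i.e. the future C4 oxygen cis to the side chain.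

**Step 5**
Reactants: 6 (2S,3S,3aR,5R,7aR)-7a-methoxy-3-methyl-2-(3,4,5-trimethoxyphenyl)-2,3,3a,4,5,7a-hexahydro-1-benzofuran-5-ol
Product: 8 (4R,6R)-6-[(1S,2S)-1-hydroxy-1-(3,4,5-trimethoxyphenyl)propan-2-yl]-4-methoxycyclohex-2-en-1-one, via methyl ether ketal 7 (not isolated)
Conditions: NaH (1.5 equiv), MeI (3 equiv), THF, 0 °C to rt; then 0.5 M aq. HCl, THF, 0 °C to rt
Reagents that add atoms: iodomethane (CI); water (O)
Why: Williamson O-methylation of the only free hydroxyl (retention, the ketal meanwhile protecting both the C1 ketone and the benzylic alcohol) followed by acid hydrolysis of the allylic mixed ketal, which opens ring B to the conjugated enone and the free benzylic alcohol; no stereocentre is made, and C6, which may epimerise or sit partly as the cyclic hemiketal, is reset in step 6.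

**Step 6**
Reactants: 8 (4R,6R)-6-[(1S,2S)-1-hydroxy-1-(3,4,5-trimethoxyphenyl)propan-2-yl]-4-methoxycyclohex-2-en-1-one
Product: 10 (4R,6R)-6-[(1S,2S)-1-hydroxy-1-(3,4,5-trimethoxyphenyl)propan-2-yl]-4-methoxy-6-(prop-2-en-1-yl)cyclohex-2-en-1-one, via dilithium enolate alkoxide 9 (not isolated)
Conditions: LiN(i-Pr)2 (2.3 equiv), THF, −78 to −40 °C; allyl bromide (1.5 equiv), −78 to −20 °C; H2O
Reagents that add atoms: allyl bromide (C=CCBr)
Why: Kinetic α′-deprotonation gives the cross-conjugated lithium dienolate (the alkoxide stays as its poorly nucleophilic lithium salt) and SN2 C-allylation (enolate alkylation) creates the quaternary C6, the allyl group entering anti to the pseudo-axial C4 methoxy and anti to the CH(OLi)Ar branch of the A(1,3)-minimised (or lithium-chelated) side chain, two matched effects that both give 6R.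

**Compound list**

1 | 3,4,5-trimethoxybenzaldehyde | COc1cc(C=O)cc(OC)c1OC | starting material
2 | (1S)-1-(3,4,5-trimethoxyphenyl)prop-2-en-1-ol | C=C[C@H](O)c1cc(OC)c(OC)c(OC)c1 | intermediate
3 | 4-methoxyphenol | COc1ccc(O)cc1 | starting material
4 | 4-methoxy-4-{[(1S)-1-(3,4,5-trimethoxyphenyl)prop-2-en-1-yl]oxy}cyclohexa-2,5-dien-1-one | C=C[C@H](OC1(OC)C=CC(=O)C=C1)c1cc(OC)c(OC)c(OC)c1 | intermediate
5 | (2S,3S,3aR,7aR)-7a-methoxy-3-methyl-2-(3,4,5-trimethoxyphenyl)-2,3,3a,7a-tetrahydro-1-benzofuran-5(4H)-one (cis-fused; aryl and 7a-OMe on the convex face, 3-methyl on the concave face) | CO[C@@]12C=CC(=O)C[C@@H]1[C@H](C)[C@@H](c1cc(OC)c(OC)c(OC)c1)O2 | intermediate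
6 | (2S,3S,3aR,5R,7aR)-7a-methoxy-3-methyl-2-(3,4,5-trimethoxyphenyl)-2,3,3a,4,5,7a-hexahydro-1-benzofuran-5-ol (5-OH cis to the C3a–C3 bond) | CO[C@@]12C=C[C@H](O)C[C@@H]1[C@H](C)[C@@H](c1cc(OC)c(OC)c(OC)c1)O2 | intermediate
7 | (2S,3S,3aR,5R,7aR)-5,7a-dimethoxy-3-methyl-2-(3,4,5-trimethoxyphenyl)-2,3,3a,4,5,7a-hexahydro-1-benzofuran | CO[C@@]12C=C[C@H](OC)C[C@@H]1[C@H](C)[C@@H](c1cc(OC)c(OC)c(OC)c1)O2 | intermediate
8 | (4R,6R)-6-[(1S,2S)-1-hydroxy-1-(3,4,5-trimethoxyphenyl)propan-2-yl]-4-methoxycyclohex-2-en-1-one | O=C1C=C[C@H](OC)C[C@@H]1[C@H](C)[C@H](O)c1cc(OC)c(OC)c(OC)c1 | intermediate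
9 | dilithium salt of 8: lithium dienolate across C1/C6 (C6 planar) and lithium alkoxide at C1′; C4 (R), C1′ (S), C2′ (S) as in 8 | [Li]OC1=C([C@H](C)[C@H](O[Li])c2cc(OC)c(OC)c(OC)c2)C[C@@H](OC)C=C1 | intermediate
10 | (4R,6R)-6-[(1S,2S)-1-hydroxy-1-(3,4,5-trimethoxyphenyl)propan-2-yl]-4-methoxy-6-(prop-2-en-1-yl)cyclohex-2-en-1-one | C=CC[C@]1([C@H](C)[C@H](O)c2cc(OC)c(OC)c(OC)c2)C[C@@H](OC)C=CC1=O | target

**Totals**

Total step count: 6. Longest linear sequence: 6 steps (1 → 2 → 4 → 5 → 6 → 8 → 10).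

**Steps most likely to fail, with fallbacks**

Step 2. The alcohol is used as the limiting reagent, so acetate, water or a second phenol may compete for the phenoxenium equivalent. The fallback sets out from 2 and returns at 4. Alcohol 2 is acylated (ClCO2Me, pyridine, CH2Cl2, 0 °C) to methyl (1S)-1-(3,4,5-trimethoxyphenyl)prop-2-en-1-yl carbonate F1. F1 then undergoes iridium-catalysed allylic etherification with hydroquinone (3 equiv, K3PO4, THF, 50 °C) using [Ir(cod)Cl]2 and the antipode of the O,O′-binaphthyl N,N-bis(1-phenylethyl)phosphoramidite ligand that is matched with the S carbonate, which reacts with net retention at the branched carbon to give 4-{[(1S)-1-(3,4,5-trimethoxyphenyl)prop-2-en-1-yl]oxy}phenol F2. Standard oxidation of this 4-alkoxyphenol with PhI(OAc)2 in MeOH at 0 °C, with methanol as the abundant nucleophile, gives 4.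

Step 3. The selection between the two enone arms rests on substrate control only, and alkene isomerisation or reduction of the enone by the iron hydride may compete. The fallback forms the same bond by an intermolecular, catalyst-controlled polar addition; it sets out from 2 and 3 and returns at 6. Redox isomerisation of 2 (RuCl2(PPh3)3, 2 mol %, toluene, 110 °C) gives 1-(3,4,5-trimethoxyphenyl)propan-1-one F3, which LiN(i-Pr)2 and Me3SiCl in THF at −78 °C convert into the Z enol ether (Z)-trimethyl{[1-(3,4,5-trimethoxyphenyl)prop-1-en-1-yl]oxy}silane F4. Phenol 3 is oxidised (PhI(OAc)2, MeOH, 0 °C) to 4,4-dimethoxycyclohexa-2,5-dien-1-one F5. Mukaiyama–Michael addition of F4 to F5 follows in toluene at −78 °C, catalysed by the HNTf2 adduct of (S)-3,3-diphenyl-1-(2-methylphenyl)tetrahydro-1H,3H-pyrrolo[1,2-c][1,3,2]oxazaborole or its antipode, whichever delivers the 5R ring centre. This gives (5R)-4,4-dimethoxy-5-[(2S)-1-oxo-1-(3,4,5-trimethoxyphenyl)propan-2-yl]cyclohex-2-en-1-one F6, with the C2′ epimer removed by chromatography since simple diastereoselection is less secure here. NaBH4/CeCl3·7H2O in MeOH at −78 °C reduces both ketones (ring carbonyl cis to the side chain, aryl ketone by Felkin–Anh control to the 1′S alcohol), and PPTS in CH2Cl2 closes the benzylic hydroxyl onto the dimethyl ketal to give 6.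

Step 6. The α′-hydrogen is tertiary and hindered, the alkoxide can close onto the ketone as a lactolate, and O-allylation or γ-deprotonation may compete. The fallback replaces the dianion alkylation by a palladium π-allyl enolate recombination; it sets out from 8 and returns at 10. Silylation (Et3SiCl, imidazole, DMF) gives (4R,6R)-4-methoxy-6-[(1S,2S)-1-(triethylsilyloxy)-1-(3,4,5-trimethoxyphenyl)propan-2-yl]cyclohex-2-en-1-one F7. LiN(SiMe3)2 in THF at −78 °C followed by allyl chloroformate gives the allyl enol carbonate allyl (4R)-4-methoxy-6-[(1S,2S)-1-(triethylsilyloxy)-1-(3,4,5-trimethoxyphenyl)propan-2-yl]cyclohexa-1,5-dien-1-yl carbonate F8. Tsuji decarboxylative allylation (Pd2(dba)3, 2.5 mol %, with the t-Bu-PHOX antipode that reinforces the substrate bias, toluene, 25 °C) forms the quaternary centre in (4R,6R)-4-methoxy-6-(prop-2-en-1-yl)-6-[(1S,2S)-1-(triethylsilyloxy)-1-(3,4,5-trimethoxyphenyl)propan-2-yl]cyclohex-2-en-1-one F9. HF·pyridine in THF removes the silyl group to give 10.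

**Further compounds**

F1 | step 2 | methyl (1S)-1-(3,4,5-trimethoxyphenyl)prop-2-en-1-yl carbonate | C=C[C@H](OC(=O)OC)c1cc(OC)c(OC)c(OC)c1
F2 | step 2 | 4-{[(1S)-1-(3,4,5-trimethoxyphenyl)prop-2-en-1-yl]oxy}phenol | C=C[C@H](Oc1ccc(O)cc1)c1cc(OC)c(OC)c(OC)c1
F3 | step 3 | 1-(3,4,5-trimethoxyphenyl)propan-1-one | CCC(=O)c1cc(OC)c(OC)c(OC)c1
F4 | step 3 | (Z)-trimethyl{[1-(3,4,5-trimethoxyphenyl)prop-1-en-1-yl]oxy}silane | C/C=C(\O[Si](C)(C)C)c1cc(OC)c(OC)c(OC)c1
F5 | step 3 | 4,4-dimethoxycyclohexa-2,5-dien-1-one | COC1(OC)C=CC(=O)C=C1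
F6 | step 3 | (5R)-4,4-dimethoxy-5-[(2S)-1-oxo-1-(3,4,5-trimethoxyphenyl)propan-2-yl]cyclohex-2-en-1-one | COC1(OC)C=CC(=O)C[C@@H]1[C@H](C)C(=O)c1cc(OC)c(OC)c(OC)c1
F7 | step 6 | (4R,6R)-4-methoxy-6-[(1S,2S)-1-(triethylsilyloxy)-1-(3,4,5-trimethoxyphenyl)propan-2-yl]cyclohex-2-en-1-one | O=C1C=C[C@H](OC)C[C@@H]1[C@H](C)[C@H](O[Si](CC)(CC)CC)c1cc(OC)c(OC)c(OC)c1
F8 | step 6 | allyl (4R)-4-methoxy-6-[(1S,2S)-1-(triethylsilyloxy)-1-(3,4,5-trimethoxyphenyl)propan-2-yl]cyclohexa-1,5-dien-1-yl carbonate | C=CCOC(=O)OC1=C([C@H](C)[C@H](O[Si](CC)(CC)CC)c2cc(OC)c(OC)c(OC)c2)C[C@@H](OC)C=C1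
F9 | step 6 | (4R,6R)-4-methoxy-6-(prop-2-en-1-yl)-6-[(1S,2S)-1-(triethylsilyloxy)-1-(3,4,5-trimethoxyphenyl)propan-2-yl]cyclohex-2-en-1-one | C=CC[C@]1([C@H](C)[C@H](O[Si](CC)(CC)CC)c2cc(OC)c(OC)c(OC)c2)C[C@@H](OC)C=CC1=O
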